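**Retrosynthetic overview**

1. Ring A is made last, in one flask, from a four-membered ring: the target comes from the silyl enol ether of the dione, and that from a 2-alkyl-3-silyloxycyclobut-2-enone plus 1-methoxyvinyllithium (1,2-addition, 4π ring opening, 6π ring closure, face-selective protonation). This forms C3–C4 and C5–C6 of ring A and breaks the C(=O)–CH2 bond of the cyclobutenone.
2. Enabling feature: in ring A the carbonyl/enol carbon C3 lies between the alkylated C2 and the methoxy carbon C4, and C5 and C6 are plain CH2 groups. C6–C1–C2–C3 is therefore a masked 3-oxycyclobut-2-enone (C3=O bonded to C6H2), C4(OMe)–C5 is methyl vinyl ether, and the α-methoxy ketone C3(=O)–C4H(OMe) is what an α-methoxyvinyl anion gives after carbonyl addition and C-protonation.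
3. The cyclobutenone comes from a [2+2] cycloaddition of ketene with a silyl ynol ether, which comes from Kowalski homologation of the cyclopentenylacetic ester.
4. The ester comes from an Ireland–Claisen rearrangement of a cis-4-silyloxycyclopent-2-enyl acetate (1,3-chirality transfer sets the ring CH and places the ring double bond). The acetate comes from Corey–Bakshi–Shibata reduction of a 2-dienyl enone, made by Negishi coupling of an α-iodoenone with a (Z)-alkenyl iodide (Stork–Zhao olefination).
5. Order of rings: the cyclopentene ring is bought as (R)-4-silyloxycyclopentenone (methyl addition sets the carbinol carbon); the temporary cyclobutenone is formed in step 14; ring A is formed in step 15.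

Key step: step 15

Assumption: the (2R,3R) antipode of O,O'-dipivaloyltartaric acid is taken as the one that protonates the dienolate on the face leading to the 6S product (4S in the target). The sense must be checked in the first run; the equally available (2S,3S) acid would replace it with no other change.

**Route**

Step 1
Reactants: 1 4-methylpent-3-en-1-ol
Product: 2 4-methylpent-3-enal
Conditions: PhI(OAc)2, TEMPO (cat.), CH2Cl2, 20 °C; solution used directly
Reagents that add atoms: none
Why: The nitroxyl-catalysed oxidation should stop at the aldehyde under neutral conditions, so the β,γ-double bond should not move into conjugation.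

Step 2
Reactants: 2 4-methylpent-3-enal
Product: 3 (2Z)-2-iodo-6-methylhepta-2,5-diene
Conditions: ethyltriphenylphosphonium iodide, n-BuLi, THF, 20 °C; I2, –78 °C; NaN(SiMe3)2, –20 °C; then 2, –78 → 20 °C
Reagents that add atoms: ethyltriphenylphosphonium iodide (CC[P+](c1ccccc1)(c1ccccc1)c1ccccc1.[I-]); iodine ([I][I])
Why: Stork–Zhao olefination with the non-stabilised α-iodo ylide should go through the kinetically preferred cis-oxaphosphetane and place iodine cis to the alkyl chain, giving the Z-iodide.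

Step 3
Reactants: 4 (4R)-4-[(tert-butyldimethylsilyl)oxy]cyclopent-2-en-1-one
Product: 5 (1S,4R)-4-[(tert-butyldimethylsilyl)oxy]-1-methylcyclopent-2-en-1-ol
Conditions: MeLi, CeCl3, THF, –78 °C
Reagents that add atoms: methyllithium (C[Li])
Why: Organocerium 1,2-addition to the enone carbonyl should occur anti to the 4-silyloxy group, which sets the tertiary carbinol (1S, OH cis to OTBS), and the weakly basic reagent avoids enolisation.

Step 4
Reactants: 5 (1S,4R)-4-[(tert-butyldimethylsilyl)oxy]-1-methylcyclopent-2-en-1-ol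
Product: 6 (1S,4R)-1-methylcyclopent-2-ene-1,4-diol
Conditions: Bu4NF, THF, 0 → 20 °C
Reagents that add atoms: none
Why: Fluoride-mediated desilylation frees the secondary allylic alcohol without touching a stereocentre.

Step 5
Reactants: 6 (1S,4R)-1-methylcyclopent-2-ene-1,4-diol
Product: 7 (4S)-4-hydroxy-4-methylcyclopent-2-en-1-one
Conditions: MnO2, CH2Cl2, 20 °C
Reagents that add atoms: none
Why: Allylic oxidation with MnO2 can only convert the secondary carbinol, so the directing stereocentre is erased on purpose and the tertiary carbinol set in step 3 is carried into an enone whose α-carbon is the future side-chain carbon.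

Step 6
Reactants: 7 (4S)-4-hydroxy-4-methylcyclopent-2-en-1-one
Product: 8 (4S)-4-methyl-4-[(triethylsilyl)oxy]cyclopent-2-en-1-one
Conditions: Et3SiOTf, 2,6-lutidine, CH2Cl2, –78 → 0 °C
Reagents that add atoms: triethylsilyl trifluoromethanesulfonate (CC[Si](CC)(CC)OS(=O)(=O)C(F)(F)F)
Why: Silyl triflate with a hindered pyridine base is the standard silylation of a tertiary alcohol and is mild enough to avoid retro-aldol opening of the β-hydroxy ketone.

Step 7
Reactants: 8 (4S)-4-methyl-4-[(triethylsilyl)oxy]cyclopent-2-en-1-one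
Product: 9 (4S)-2-iodo-4-methyl-4-[(triethylsilyl)oxy]cyclopent-2-en-1-one
Conditions: I2, pyridine, CH2Cl2, 0 → 20 °C
Reagents that add atoms: iodine ([I][I])
Why: α-Iodination of a cyclic enone by conjugate addition of pyridine, iodination of the enolate and elimination (Baylis–Hillman-type mechanism) should place iodine only at C2.

Step 8
Reactants: 9 (4S)-2-iodo-4-methyl-4-[(triethylsilyl)oxy]cyclopent-2-en-1-one; 3 (2Z)-2-iodo-6-methylhepta-2,5-diene
Product: 12 (4S)-4-methyl-2-[(2Z)-6-methylhepta-2,5-dien-2-yl]-4-[(triethylsilyl)oxy]cyclopent-2-en-1-one, via alkenyllithium 10 (not isolated), via alkenylzinc chloride 11 (not isolated)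
Conditions: 3, t-BuLi (2 equiv), Et2O, –78 °C; ZnCl2, THF, –78 → 0 °C; then 9, Pd2(dba)3 (cat.), tri(2-furyl)phosphine (cat.), THF/DMF, 20 °C
Reagents that add atoms: none
Why: Negishi coupling: iodine–lithium exchange, transmetalation to zinc and the zerovalent-palladium-catalysed coupling with the α-iodoenone all proceed with retention of alkene geometry, so the ring carbon ends cis to the CH2 group.

Step 9
Reactants: 12 (4S)-4-methyl-2-[(2Z)-6-methylhepta-2,5-dien-2-yl]-4-[(triethylsilyl)oxy]cyclopent-2-en-1-one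
Product: 13 (1R,4S)-4-methyl-2-[(2Z)-6-methylhepta-2,5-dien-2-yl]-4-[(triethylsilyl)oxy]cyclopent-2-en-1-ol
Conditions: (S)-2-methyl-CBS-oxazaborolidine (0.2 equiv), catecholborane, toluene, –78 °C
Reagents that add atoms: none
Why: Corey–Bakshi–Shibata reduction with the α-substituted alkene side as the large group should deliver hydride to the face anti to the silyloxy group (catalyst and substrate bias matched), giving the 1R alcohol cis to OSiEt3, and catecholborane does not hydroborate the alkenes.

Step 10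
Reactants: 13 (1R,4S)-4-methyl-2-[(2Z)-6-methylhepta-2,5-dien-2-yl]-4-[(triethylsilyl)oxy]cyclopent-2-en-1-ol
Product: 14 (1R,4S)-4-methyl-2-[(2Z)-6-methylhepta-2,5-dien-2-yl]-4-[(triethylsilyl)oxy]cyclopent-2-en-1-yl acetate
Conditions: Ac2O, Et3N, DMAP (cat.), CH2Cl2, 0 → 20 °C
Reagents that add atoms: acetic anhydride (CC(=O)OC(C)=O)
Why: Acyl transfer to the secondary allylic alcohol installs the two carbons that become the CH2 linker and C1 of ring A.

Step 11
Reactants: 14 (1R,4S)-4-methyl-2-[(2Z)-6-methylhepta-2,5-dien-2-yl]-4-[(triethylsilyl)oxy]cyclopent-2-en-1-yl acetate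
Product: 17 2-[(1R,5S)-5-methyl-2-[(2Z)-6-methylhepta-2,5-dien-2-yl]-5-[(triethylsilyl)oxy]cyclopent-2-en-1-yl]acetic acid, via silyl ketene acetal 15 (not isolated), via trimethylsilyl ester 16 (not isolated)
Conditions: LiN(iPr)2, Me3SiCl, THF, –78 → 50 °C; then aqueous citric acid
Reagents that add atoms: none
Why: Ireland–Claisen rearrangement is suprafacial, so the new C–C bond forms at the ring carbon next to the quaternary centre on the face that carried the acetate oxygen (cis to OSiEt3), which sets the ring CH (1R) by 1,3-chirality transfer and moves the double bond to its position in the target.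

Step 12
Reactants: 17 2-[(1R,5S)-5-methyl-2-[(2Z)-6-methylhepta-2,5-dien-2-yl]-5-[(triethylsilyl)oxy]cyclopent-2-en-1-yl]acetic acid
Product: 18 methyl 2-[(1R,5S)-5-methyl-2-[(2Z)-6-methylhepta-2,5-dien-2-yl]-5-[(triethylsilyl)oxy]cyclopent-2-en-1-yl]acetate
Conditions: MeI, K2CO3, DMF, 20 °C
Reagents that add atoms: iodomethane (C[I])
Why: Carboxylate O-alkylation gives the ester needed for homologation; the stereocentre is β to the carbonyl and cannot epimerise.

Step 13
Reactants: 18 methyl 2-[(1R,5S)-5-methyl-2-[(2Z)-6-methylhepta-2,5-dien-2-yl]-5-[(triethylsilyl)oxy]cyclopent-2-en-1-yl]acetate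
Product: 21 triethyl{[(1S,2R)-1-methyl-3-[(2Z)-6-methylhepta-2,5-dien-2-yl]-2-{3-[(triisopropylsilyl)oxy]prop-2-yn-1-yl}cyclopent-3-en-1-yl]oxy}silane, via lithium bromoenolate 19 (not isolated), via lithium ynolate 20 (not isolated)
Conditions: CH2Br2, lithium 2,2,6,6-tetramethylpiperidide, THF, –78 °C; n-BuLi (2.2 equiv), –78 → 0 °C; iPr3SiOTf, –78 → 0 °C
Reagents that add atoms: dibromomethane (BrCBr); triisopropylsilyl trifluoromethanesulfonate (CC(C)[Si](OS(=O)(=O)C(F)(F)F)(C(C)C)C(C)C)
Why: Kowalski homologation: addition of LiCHBr2, bromine–lithium exchange with loss of methoxide, deprotonation and carbenoid 1,2-shift give the ynolate, which the bulky silyl triflate should silylate on oxygen.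

Step 14
Reactants: 21 triethyl{[(1S,2R)-1-methyl-3-[(2Z)-6-methylhepta-2,5-dien-2-yl]-2-{3-[(triisopropylsilyl)oxy]prop-2-yn-1-yl}cyclopent-3-en-1-yl]oxy}silane
Product: 22 2-{[(1R,5S)-5-methyl-2-[(2Z)-6-methylhepta-2,5-dien-2-yl]-5-[(triethylsilyl)oxy]cyclopent-2-en-1-yl]methyl}-3-[(triisopropylsilyl)oxy]cyclobut-2-en-1-one
Conditions: ketene (gas, from pyrolysis of acetone), CH2Cl2, 0 → 20 °C
Reagents that add atoms: ketene (C=C=O)
Why: In the [2+2] cycloaddition of ketene with a siloxyalkyne the nucleophilic β-carbon of the ynol ether attacks the ketene carbonyl carbon, so the 2-alkyl-3-silyloxycyclobut-2-enone with an unsubstituted C4 methylene should form as the only regioisomer.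

Step 15
Reactants: 22 2-{[(1R,5S)-5-methyl-2-[(2Z)-6-methylhepta-2,5-dien-2-yl]-5-[(triethylsilyl)oxy]cyclopent-2-en-1-yl]methyl}-3-[(triisopropylsilyl)oxy]cyclobut-2-en-1-one; 23 methyl vinyl ether
Product: 28 (6S)-6-methoxy-2-{[(1R,5S)-5-methyl-2-[(2Z)-6-methylhepta-2,5-dien-2-yl]-5-[(triethylsilyl)oxy]cyclopent-2-en-1-yl]methyl}-3-[(triisopropylsilyl)oxy]cyclohex-2-en-1-one, via 1-methoxyvinyllithium 24 (not isolated), via lithium cyclobutenolate 25 (not isolated), via lithium trienolate 26 (not isolated), via lithium dienolate 27 (not isolated)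
Conditions: 23 (3 equiv), t-BuLi (1.3 equiv), THF, –78 → 0 °C; 22, THF, –78 → 20 °C; then (2R,3R)-O,O'-dipivaloyltartaric acid (2 equiv), THF, –78 °C
Reagents that add atoms: none
Why: Proposed new method: 1-methoxyvinyllithium should add 1,2 to the carbonyl of the vinylogous silyl ester (forming C3–C4 of ring A), the cyclobutenolate should undergo oxyanion-accelerated conrotatory 4π ring opening with the oxide rotating outward and the methoxyvinyl group inward, and the cis-trienolate should close by thermal disrotatory 6π-electrocyclisation between its two CH2 termini (forming C5–C6), the closest known reaction type being the ring expansion of cyclobutenones to cyclohexenones by addition of alkenyllithiums. The net result is insertion of the two carbons of methyl vinyl ether into the C(=O)–CH2 bond of the four-membered ring, which delivers the whole oxidation pattern of ring A (enol ether at C1, ketone at C3, methoxy at C4) in one flask. Ring A is closed in the electrocyclic mode (6π, disrotatory), and because both termini are CH2 groups the closure itself creates no stereocentre. The only new stereocentre, C6 of the product (C4 of the target), arises when the cross-conjugated lithium dienolate is protonated on carbon by the chiral diacid, so the controlling element is the configuration of the proton donor; the closest known type for this part is the enantioselective protonation of lithium enolates of α-oxygenated ketones by O,O'-diacyltartaric acids, which has not been shown on a cyclic α-methoxy dienolate. The step needs 1,2- over 1,4-addition (hard organolithium, poorly electrophilic β-silyloxy carbon), inward rotation of the alkenyl group (strong outward preference of the oxide) and C- over O-protonation (C6 is the only carbon terminus of the cross-conjugated enolate, and the quench is made at –78 °C).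

Step 16
Reactants: 28 (6S)-6-methoxy-2-{[(1R,5S)-5-methyl-2-[(2Z)-6-methylhepta-2,5-dien-2-yl]-5-[(triethylsilyl)oxy]cyclopent-2-en-1-yl]methyl}-3-[(triisopropylsilyl)oxy]cyclohex-2-en-1-one
Product: 29 (4S)-3-hydroxy-2-{[(1R,5S)-5-hydroxy-5-methyl-2-[(2Z)-6-methylhepta-2,5-dien-2-yl]cyclopent-2-en-1-yl]methyl}-4-methoxycyclohex-2-en-1-one
Conditions: HF·pyridine, pyridine, THF, 0 → 20 °C
Reagents that add atoms: none
Why: Buffered fluoride should cleave the vinylogous silyl ester and the tertiary triethylsilyl ether in one operation, releasing the dione as its enol without base that could epimerise the methoxy-bearing carbon.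

**Compound list**

1 | 4-methylpent-3-en-1-ol | CC(C)=CCCO | starting material
2 | 4-methylpent-3-enal | CC(C)=CCC=O | intermediate
3 | (2Z)-2-iodo-6-methylhepta-2,5-diene | C/C(I)=C/CC=C(C)C | intermediate
4 | (4R)-4-[(tert-butyldimethylsilyl)oxy]cyclopent-2-en-1-one | O=C1C=C[C@H](O[Si](C)(C)C(C)(C)C)C1 | starting material
5 | (1S,4R)-4-[(tert-butyldimethylsilyl)oxy]-1-methylcyclopent-2-en-1-ol | C[C@@]1(O)C=C[C@H](O[Si](C)(C)C(C)(C)C)C1 | intermediate
6 | (1S,4R)-1-methylcyclopent-2-ene-1,4-diol | C[C@@]1(O)C=C[C@H](O)C1 | intermediate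
7 | (4S)-4-hydroxy-4-methylcyclopent-2-en-1-one | C[C@@]1(O)C=CC(=O)C1 | intermediate
8 | (4S)-4-methyl-4-[(triethylsilyl)oxy]cyclopent-2-en-1-one | C[C@@]1(O[Si](CC)(CC)CC)C=CC(=O)C1 | intermediate
9 | (4S)-2-iodo-4-methyl-4-[(triethylsilyl)oxy]cyclopent-2-en-1-one | C[C@@]1(O[Si](CC)(CC)CC)C=C(I)C(=O)C1 | intermediate
10 | [(2E)-6-methylhepta-2,5-dien-2-yl]lithium (lithium cis to the CH2 group) | [Li]/C(C)=C\CC=C(C)C | intermediate (not isolated)
11 | chloro[(2Z)-6-methylhepta-2,5-dien-2-yl]zinc | Cl[Zn]/C(C)=C\CC=C(C)C | intermediate (not isolated)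
12 | (4S)-4-methyl-2-[(2Z)-6-methylhepta-2,5-dien-2-yl]-4-[(triethylsilyl)oxy]cyclopent-2-en-1-one | C[C@@]1(O[Si](CC)(CC)CC)C=C(/C(C)=C\CC=C(C)C)C(=O)C1 | intermediate
13 | (1R,4S)-4-methyl-2-[(2Z)-6-methylhepta-2,5-dien-2-yl]-4-[(triethylsilyl)oxy]cyclopent-2-en-1-ol | C[C@@]1(O[Si](CC)(CC)CC)C=C(/C(C)=C\CC=C(C)C)[C@H](O)C1 | intermediate
14 | (1R,4S)-4-methyl-2-[(2Z)-6-methylhepta-2,5-dien-2-yl]-4-[(triethylsilyl)oxy]cyclopent-2-en-1-yl acetate | C[C@@]1(O[Si](CC)(CC)CC)C=C(/C(C)=C\CC=C(C)C)[C@H](OC(C)=O)C1 | intermediate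
15 | trimethylsilyl ketene acetal of 14 | C[C@@]1(O[Si](CC)(CC)CC)C=C(/C(C)=C\CC=C(C)C)[C@H](OC(=C)O[Si](C)(C)C)C1 | intermediate (not isolated)
16 | trimethylsilyl 2-[(1R,5S)-5-methyl-2-[(2Z)-6-methylhepta-2,5-dien-2-yl]-5-[(triethylsilyl)oxy]cyclopent-2-en-1-yl]acetate | C[C@]1(O[Si](CC)(CC)CC)CC=C(/C(C)=C\CC=C(C)C)[C@H]1CC(=O)O[Si](C)(C)C | intermediate (not isolated)
17 | 2-[(1R,5S)-5-methyl-2-[(2Z)-6-methylhepta-2,5-dien-2-yl]-5-[(triethylsilyl)oxy]cyclopent-2-en-1-yl]acetic acid | C[C@]1(O[Si](CC)(CC)CC)CC=C(/C(C)=C\CC=C(C)C)[C@H]1CC(=O)O | intermediate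
18 | methyl 2-[(1R,5S)-5-methyl-2-[(2Z)-6-methylhepta-2,5-dien-2-yl]-5-[(triethylsilyl)oxy]cyclopent-2-en-1-yl]acetate | C[C@]1(O[Si](CC)(CC)CC)CC=C(/C(C)=C\CC=C(C)C)[C@H]1CC(=O)OC | intermediate
19 | lithium enolate of the bromomethyl ketone derived from 18 | C[C@]1(O[Si](CC)(CC)CC)CC=C(/C(C)=C\CC=C(C)C)[C@H]1CC(O[Li])=CBr | intermediate (not isolated)
20 | lithium 3-[(1R,5S)-5-methyl-2-[(2Z)-6-methylhepta-2,5-dien-2-yl]-5-[(triethylsilyl)oxy]cyclopent-2-en-1-yl]prop-1-yn-1-olate | C[C@]1(O[Si](CC)(CC)CC)CC=C(/C(C)=C\CC=C(C)C)[C@H]1CC#CO[Li] | intermediate (not isolated)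
21 | triethyl{[(1S,2R)-1-methyl-3-[(2Z)-6-methylhepta-2,5-dien-2-yl]-2-{3-[(triisopropylsilyl)oxy]prop-2-yn-1-yl}cyclopent-3-en-1-yl]oxy}silane | C[C@]1(O[Si](CC)(CC)CC)CC=C(/C(C)=C\CC=C(C)C)[C@H]1CC#CO[Si](C(C)C)(C(C)C)C(C)C | intermediate
22 | 2-{[(1R,5S)-5-methyl-2-[(2Z)-6-methylhepta-2,5-dien-2-yl]-5-[(triethylsilyl)oxy]cyclopent-2-en-1-yl]methyl}-3-[(triisopropylsilyl)oxy]cyclobut-2-en-1-one | C[C@]1(O[Si](CC)(CC)CC)CC=C(/C(C)=C\CC=C(C)C)[C@H]1CC2=C(O[Si](C(C)C)(C(C)C)C(C)C)CC2=O | intermediate
23 | methyl vinyl ether | COC=C | starting material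
24 | (1-methoxyvinyl)lithium | [Li]C(=C)OC | intermediate (not isolated)
25 | lithium 1-(1-methoxyvinyl)-2-{[(1R,5S)-5-methyl-2-[(2Z)-6-methylhepta-2,5-dien-2-yl]-5-[(triethylsilyl)oxy]cyclopent-2-en-1-yl]methyl}-3-[(triisopropylsilyl)oxy]cyclobut-2-en-1-olate (both configurations at the carbinol carbon) | C[C@]1(O[Si](CC)(CC)CC)CC=C(/C(C)=C\CC=C(C)C)[C@H]1CC2=C(O[Si](C(C)C)(C(C)C)C(C)C)CC2(O[Li])C(=C)OC | intermediate (not isolated)
26 | lithium (3E)-2-methoxy-4-{[(1R,5S)-5-methyl-2-[(2Z)-6-methylhepta-2,5-dien-2-yl]-5-[(triethylsilyl)oxy]cyclopent-2-en-1-yl]methyl}-5-[(triisopropylsilyl)oxy]hexa-1,3,5-trien-3-olate (the two vinyl groups cis on the central double bond) | C[C@]1(O[Si](CC)(CC)CC)CC=C(/C(C)=C\CC=C(C)C)[C@H]1C/C(C(=C)O[Si](C(C)C)(C(C)C)C(C)C)=C(\O[Li])C(=C)OC | intermediate (not isolated)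
27 | lithium 2-methoxy-6-{[(1R,5S)-5-methyl-2-[(2Z)-6-methylhepta-2,5-dien-2-yl]-5-[(triethylsilyl)oxy]cyclopent-2-en-1-yl]methyl}-5-[(triisopropylsilyl)oxy]cyclohexa-1,5-dien-1-olate | C[C@]1(O[Si](CC)(CC)CC)CC=C(/C(C)=C\CC=C(C)C)[C@H]1CC2=C(O[Si](C(C)C)(C(C)C)C(C)C)CCC(OC)=C2O[Li] | intermediate (not isolated)
28 | (6S)-6-methoxy-2-{[(1R,5S)-5-methyl-2-[(2Z)-6-methylhepta-2,5-dien-2-yl]-5-[(triethylsilyl)oxy]cyclopent-2-en-1-yl]methyl}-3-[(triisopropylsilyl)oxy]cyclohex-2-en-1-one | C[C@]1(O[Si](CC)(CC)CC)CC=C(/C(C)=C\CC=C(C)C)[C@H]1CC2=C(O[Si](C(C)C)(C(C)C)C(C)C)CC[C@H](OC)C2=O | intermediate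
29 | (4S)-3-hydroxy-2-{[(1R,5S)-5-hydroxy-5-methyl-2-[(2Z)-6-methylhepta-2,5-dien-2-yl]cyclopent-2-en-1-yl]methyl}-4-methoxycyclohex-2-en-1-one | CO[C@H]1CCC(=O)C(C[C@@H]2C(/C(C)=C\CC=C(C)C)=CC[C@]2(C)O)=C1O | target

**Totals**

Total step count: 16. Longest linear sequence: 14 steps (steps 3 to 16, from compound 4); steps 1 and 2 form the side-chain branch.

**Steps most likely to fail**

1. Step 15 (proposed new method). The protonation may show poor facial discrimination, or may take place on oxygen and be followed by unselective tautomerisation, so that the configuration at C6 is not controlled. The fallback sets out from 22 and 23 and uses only known chemistry: the same addition, ring opening and ring closure are run to dienolate 27, which is quenched with acetic acid at –78 °C without a chiral reagent. This should give 28 together with its epimer (6R)-6-methoxy-2-{[(1R,5S)-5-methyl-2-[(2Z)-6-methylhepta-2,5-dien-2-yl]-5-[(triethylsilyl)oxy]cyclopent-2-en-1-yl]methyl}-3-[(triisopropylsilyl)oxy]cyclohex-2-en-1-one F1. The two diastereomers are separated by preparative HPLC, and F1 is returned to dienolate 27 by kinetic deprotonation at C6 (LiN(iPr)2, THF, –78 °C) and quenched again, so that material is cycled into 28, where the route is rejoined.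

2. Step 13. LiCHBr2 or the amide base may enolise the ester instead of adding to it, or the ynolate may be silylated on carbon to give a silylketene. The fallback sets out from 18. Reduction with i-Bu2AlH (CH2Cl2, –78 °C) should give 2-[(1R,5S)-5-methyl-2-[(2Z)-6-methylhepta-2,5-dien-2-yl]-5-[(triethylsilyl)oxy]cyclopent-2-en-1-yl]acetaldehyde F2. Ohira–Bestmann homologation (dimethyl (1-diazo-2-oxopropyl)phosphonate, K2CO3, MeOH) should then give triethyl{[(1S,2R)-1-methyl-3-[(2Z)-6-methylhepta-2,5-dien-2-yl]-2-(prop-2-yn-1-yl)cyclopent-3-en-1-yl]oxy}silane F3. Its lithium acetylide (n-BuLi, THF, –78 °C) is oxidised with lithium tert-butyl peroxide to the ynolate 20, which is silylated with iPr3SiOTf; the route is rejoined at 21.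

3. Step 11. The acetate enolate may self-condense or fragment, or the rearrangement at the hindered terminus next to the quaternary carbon may be slow enough for the silyl ketene acetal to decompose. The fallback sets out from alcohol 13. Johnson–Claisen rearrangement (triethyl orthoacetate, propionic acid cat., xylene, 140 °C) proceeds through a neutral ketene acetal with the same suprafacial chirality transfer and should give ethyl 2-[(1R,5S)-5-methyl-2-[(2Z)-6-methylhepta-2,5-dien-2-yl]-5-[(triethylsilyl)oxy]cyclopent-2-en-1-yl]acetate F4. F4 takes the place of 18 in the homologation of step 13, and the route is rejoined at 21.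

**Further compounds**

F1 | step 15 | (6R)-6-methoxy-2-{[(1R,5S)-5-methyl-2-[(2Z)-6-methylhepta-2,5-dien-2-yl]-5-[(triethylsilyl)oxy]cyclopent-2-en-1-yl]methyl}-3-[(triisopropylsilyl)oxy]cyclohex-2-en-1-one | C[C@]1(O[Si](CC)(CC)CC)CC=C(/C(C)=C\CC=C(C)C)[C@H]1CC2=C(O[Si](C(C)C)(C(C)C)C(C)C)CC[C@@H](OC)C2=O
F2 | step 13 | 2-[(1R,5S)-5-methyl-2-[(2Z)-6-methylhepta-2,5-dien-2-yl]-5-[(triethylsilyl)oxy]cyclopent-2-en-1-yl]acetaldehyde | C[C@]1(O[Si](CC)(CC)CC)CC=C(/C(C)=C\CC=C(C)C)[C@H]1CC=O
F3 | step 13 | triethyl{[(1S,2R)-1-methyl-3-[(2Z)-6-methylhepta-2,5-dien-2-yl]-2-(prop-2-yn-1-yl)cyclopent-3-en-1-yl]oxy}silane | C[C@]1(O[Si](CC)(CC)CC)CC=C(/C(C)=C\CC=C(C)C)[C@H]1CC#C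
F4 | step 11 | ethyl 2-[(1R,5S)-5-methyl-2-[(2Z)-6-methylhepta-2,5-dien-2-yl]-5-[(triethylsilyl)oxy]cyclopent-2-en-1-yl]acetate | C[C@]1(O[Si](CC)(CC)CC)CC=C(/C(C)=C\CC=C(C)C)[C@H]1CC(=O)OCC
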